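The route rests on disconnecting C14–C19 in ring C. C14 is a tertiary carbinol, C19 a methyl-bearing quaternary carbon, and C18 next to it carries the ring D oxygen, which is what remains after a carbon radical born from an epoxide attacks a carbonyl group. In one operation Cp2TiCl opens a C18–C19 epoxide and the C19 radical adds 6-exo to the C14 ketone. This closes ring C, forms C14–C19, sets both stereocentres and frees the C18 hydroxyl for ring D. The precursor is a ring A/B ketone (C3 triethylsilyl ether, C10 methylene) joined through C12–C13 to C14=O, carrying the C15 methyl, the (18S,19S)-epoxide and the C22–C23 alkene.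

Key step: step 17

Remarks before the steps
- Numbering is the open-chain one (C2 to C23): ring A is the oxepane O/C2–C7, ring B is C6–C11, ring C is C14–C19, ring D is the oxepanone O/C18–C23.
- Stereochemical check: the target is 3R,6S,7S,11R,14S,15S,18S,19R. The pairs C6/C7 and C18/C19 have the same absolute sense, so one epoxide, (2S,3S)-2,3-epoxygeraniol, serves both halves. Precursor 23 is 15S,18S,19S, and C18 passes into 25 with retention.
- Design choices for the precursor:
  - C3 is carried as the Et3Si ether, which step 7 installs directly and which is removed more easily than a bulkier silyl ether at this neopentyl position.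
  - The C14 ketone is made by aldehyde addition and oxidation, so that no free carboxylic acid ever sits five atoms from the epoxide.
  - The C22–C23 alkene stays as the only unsaturation near C19, because it offers the radical no 5-exo or 6-endo path.
  - Triflate 3 is prepared fresh for steps 3 and 12.
- Assumption: compounds 4, 7 and 15 and both enantiomers of the Shi ketone are purchased.

Step 1
Reactants: 1 geraniol
Product: 2 (2S,3S)-2,3-epoxygeraniol
Conditions: Ti(OiPr)4 (5 mol%), L-(+)-diethyl tartrate (7 mol%), t-BuOOH, 4 Å MS, CH2Cl2, −20 °C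
Reagents that add atoms: tert-butyl hydroperoxide, CC(C)(C)OO
Why: Sharpless asymmetric epoxidation of the allylic alcohol, in which the L-(+)-tartrate titanium complex delivers oxygen to the face that gives the (2S,3S)-epoxide (later C7/C6 and C18/C19) and the remote trisubstituted alkene is left alone.

Step 2
Reactants: 2 (2S,3S)-2,3-epoxygeraniol
Product: 3 (2S,3S)-2,3-epoxygeranyl trifluoromethanesulfonate
Conditions: Tf2O, 2,6-lutidine, CH2Cl2, −78 °C; used at once
Reagents that add atoms: trifluoromethanesulfonic anhydride, O=S(=O)(OS(=O)(=O)C(F)(F)F)C(F)(F)F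
Why: O-sulfonylation of a primary alcohol with a hindered base at low temperature, which touches no stereocentre; the product is used cold because epoxy triflates do not keep.

Step 3
Reactants: 3 (2S,3S)-2,3-epoxygeranyl trifluoromethanesulfonate; 4 dimethyl (2-oxopropyl)phosphonate
Product: 6 dimethyl [(5S,6S)-5,6-epoxy-6,10-dimethyl-2-oxoundec-9-en-1-yl]phosphonate, via phosphonate dianion 5 (not isolated)
Conditions: 4, NaH, THF, 0 °C; n-BuLi, 0 °C; then 3, −78 → 0 °C
Reagents that add atoms: none
Why: γ-alkylation of a β-keto phosphonate dianion, which reacts at its terminal carbon by SN2 displacement of the primary triflate far faster than it could open the trisubstituted epoxide, forming C8–C9.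

Step 4
Reactants: 6 dimethyl [(5S,6S)-5,6-epoxy-6,10-dimethyl-2-oxoundec-9-en-1-yl]phosphonate; 7 benzyloxyacetaldehyde
Product: 8 (2E,7S,8S)-1-benzyloxy-7,8-epoxy-8,12-dimethyltrideca-2,11-dien-4-one
Conditions: Ba(OH)2, THF/H2O (40:1), rt
Reagents that add atoms: none
Why: Horner–Wadsworth–Emmons olefination under mild barium hydroxide conditions that spare the epoxide, giving the (E)-enone and bringing in C12 and C13 with the C13 oxygen as a benzyl ether.

Step 5
Reactants: 8 (2E,7S,8S)-1-benzyloxy-7,8-epoxy-8,12-dimethyltrideca-2,11-dien-4-one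
Product: 9 (2E,7S,8S,11R)-1-benzyloxy-7,8:11,12-diepoxy-8,12-dimethyltridec-2-en-4-one
Conditions: D-fructose-derived Shi ketone (30 mol%), Oxone (2KHSO5·KHSO4·K2SO4), K2CO3, Bu4NHSO4, MeCN/CH2(OMe)2/aq. Na2B4O7 buffer, 0 °C
Reagents that add atoms: potassium peroxymonosulfate, [K+].[O-]S(=O)(=O)OO
Why: Shi asymmetric epoxidation, in which the chiral dioxirane attacks the electron-rich trisubstituted C2–C3 alkene through a spiro transition state, ignores the electron-poor enone, and with the D-fructose catalyst sets C3 as R.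

Step 6
Reactants: 9 (2E,7S,8S,11R)-1-benzyloxy-7,8:11,12-diepoxy-8,12-dimethyltridec-2-en-4-one
Product: 10 (Z)-triethylsilyl enol ether of 9 (C10–OSiEt3 with C10=C11)
Conditions: Et3SiH, RhCl(PPh3)3 (2 mol%), benzene, 50 °C
Reagents that add atoms: triethylsilane, CC[SiH](CC)CC
Why: rhodium-catalysed 1,4-hydrosilylation of the enone, which places the enol double bond regiospecifically between C10 and C11 (mainly Z) and leaves both epoxides intact.

Step 7
Reactants: 10 (Z)-triethylsilyl enol ether of 9
Product: 11 trans-fused ring A/B ketone (oxepane with C3 OSiEt3 and ring B with C10 ketone and equatorial C11 CH2CH2OBn; 3R,6S,7S,11S)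
Conditions: Et3SiOTf (1.1 equiv), 2,6-di-tert-butyl-4-methylpyridine, CH2Cl2, −78 °C; NaHCO3 work-up; then DBU (cat.), CH2Cl2, rt
Reagents that add atoms: triethylsilyl trifluoromethanesulfonate, CC[Si](CC)(CC)OS(=O)(=O)C(F)(F)F (its silyl group ends on O3; the silyl group of the enol ether is given back as the same reagent)
Why: silyl triflate-promoted tandem oxa- and carbacyclisation of a 1,5-diepoxide terminated by an enol silane, in which the silylated C2–C3 epoxide is opened at tertiary C2 by the C6–C7 epoxide oxygen and the resulting bicyclic oxonium ion is opened at C6 with inversion by C11, so rings A and B close together with C6 (axial methyl), C7 and C3 dictated by the two epoxides, and DBU then settles C11 with its chain equatorial.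

Step 8
Reactants: 11 trans-fused ring A/B ketone
Product: 12 ring A/B C10 methylene compound with C13 benzyl ether (3R,6S,7S,11R)
Conditions: Ph3PCH3Br, KOtBu, toluene, 80 °C
Reagents that add atoms: methyltriphenylphosphonium bromide, C[P+](c1ccccc1)(c1ccccc1)c1ccccc1.[Br-]
Why: Wittig methylenation of the hindered ring B ketone at elevated temperature; C11 is already in its thermodynamic configuration, so enolisation under the basic conditions does no harm.

Step 9
Reactants: 12 ring A/B C10 methylene compound with C13 benzyl ether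
Product: 13 ring A/B C13 alcohol
Conditions: lithium 4,4′-di-tert-butylbiphenylide, THF, −78 °C; NH4Cl
Reagents that add atoms: none
Why: reductive cleavage of the benzyl ether by an arene radical anion, which unlike hydrogenolysis leaves the 1,1-disubstituted alkene and the silyl ether untouched.

Step 10
Reactants: 13 ring A/B C13 alcohol
Product: 14 ring A/B C13 iodide
Conditions: I2, PPh3, imidazole, CH2Cl2, 0 °C → rt
Reagents that add atoms: iodine, II
Why: Appel-type iodination of an unhindered primary alcohol through its alkoxyphosphonium salt, buffered by imidazole so that the silyl ether and the alkene survive.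

Step 11
Reactants: 15 (R)-3-bromo-2-methylpropan-1-ol
Product: 16 (R)-(3-bromo-2-methylpropoxy)(tert-butyl)dimethylsilane
Conditions: TBSCl, imidazole, CH2Cl2, rt
Reagents that add atoms: tert-butyldimethylsilyl chloride, CC(C)(C)[Si](C)(C)Cl
Why: standard silylation of a primary alcohol; the purchased stereocentre that becomes C15 is not involved.

Step 12
Reactants: 16 (R)-(3-bromo-2-methylpropoxy)(tert-butyl)dimethylsilane; 3 (2S,3S)-2,3-epoxygeranyl trifluoromethanesulfonate
Product: 18 tert-butyldimethylsilyl ether of (2S,5S,6S)-5,6-epoxy-2,6,10-trimethylundec-9-en-1-ol, via Grignard reagent 17 (not isolated)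
Conditions: Mg, THF, 40 °C; then CuI (10 mol%), 3 in Et2O, −78 → −20 °C
Reagents that add atoms: none
Why: copper-catalysed SN2 coupling of a primary alkylmagnesium bromide with a primary triflate, which is much faster than opening of the trisubstituted epoxide and forms C16–C17 without touching C15, C18 or C19.

Step 13
Reactants: 18 tert-butyldimethylsilyl ether of (2S,5S,6S)-5,6-epoxy-2,6,10-trimethylundec-9-en-1-ol
Product: 19 (2S,5S,6S)-5,6-epoxy-2,6,10-trimethylundec-9-en-1-ol
Conditions: Bu4NF, THF, 0 °C → rt
Reagents that add atoms: none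
Why: fluoride cleavage of the primary silyl ether under non-acidic conditions that keep the epoxide closed.

Step 14
Reactants: 19 (2S,5S,6S)-5,6-epoxy-2,6,10-trimethylundec-9-en-1-ol
Product: 20 (2S,5S,6S)-5,6-epoxy-2,6,10-trimethylundec-9-enal
Conditions: SO3·pyridine, DMSO, i-Pr2NEt, CH2Cl2, 0 °C
Reagents that add atoms: none
Why: Parikh–Doering oxidation, chosen because its mildly basic medium neither opens the epoxide nor epimerises the α-methyl aldehyde at C15.

Step 15
Reactants: 14 ring A/B C13 iodide; 20 (2S,5S,6S)-5,6-epoxy-2,6,10-trimethylundec-9-enal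
Product: 22 C14 secondary alcohol joining ring A/B to the C15–C23 epoxy chain (both C14 epimers), via alkyllithium 21 (not isolated)
Conditions: 14, t-BuLi (2.1 equiv), Et2O/pentane, −78 °C; then 20, −78 °C; NH4Cl at −78 °C
Reagents that add atoms: none
Why: iodine–lithium exchange gives the primary C13 alkyllithium, which adds to the aldehyde at −78 °C faster than it deprotonates C15 or attacks the epoxide; the new carbinol centre C14 forms unselectively and is erased in the next step.

Step 16
Reactants: 22 C14 secondary alcohol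
Product: 23 ring A/B C14 ketone with C18–C19 epoxide and C22–C23 alkene (3R,6S,7S,11R,15S,18S,19S)
Conditions: Dess–Martin periodinane, NaHCO3, CH2Cl2, 0 °C → rt
Reagents that add atoms: none
Why: buffered Dess–Martin oxidation of the secondary alcohol to the C14 ketone, with no acid to open the epoxide and no base to epimerise C15.

Step 17
Reactants: 23 ring A/B C14 ketone with C18–C19 epoxide and C22–C23 alkene
Product: 25 rings A, B and C diol with C14 and C18 hydroxyls and the C20–C23 homoprenyl chain (3R,6S,7S,11R,14S,15S,18S,19R), via titanium dialkoxide 24 (not isolated)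
Conditions: Cp2TiCl2 (2.5 equiv), Zn dust, THF, rt (green Cp2TiCl); added slowly to 23 in THF (0.01 M), rt; aq. NaH2PO4
Reagents that add atoms: none
Why: Cp2TiCl (trivalent titanium) transfers one electron to the epoxide, which opens at its more substituted carbon to a titanium alkoxide on C18 and a tertiary radical on C19; the radical adds to the titanium-coordinated C14 carbonyl carbon and a second Cp2TiCl traps the alkoxy radical as a tetravalent titanium alkoxide, which makes the addition irreversible. The closest known reaction type is the titanocene-mediated reductive cyclisation of epoxy ketones to cycloalkanols. Ring C closes in the 6-exo-trig mode onto C=O, the only alternatives from C19 being 4-exo or 5-endo attack on the C22–C23 alkene. C18 is carried over from the epoxide with retention, and the new centres C19 and C14 are set in a chair transition state in which the preset C15 methyl and the C18 titanoxy group are equatorial, the C20 chain on the radical carbon and the C13 chain on the carbonyl carbon take the outer positions, and the carbonyl oxygen becomes axial, trans to the C19 methyl. The step needs the radical to cyclise before a second titanium reduces it, which slow addition of the reagent and the sluggish capture of tertiary radicals by Cp2TiCl should secure, and it needs chemoselectivity, which follows because the silyl ether, both alkenes and the ring A ether are inert to Cp2TiCl.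

Step 18
Reactants: 25 rings A, B and C diol
Product: 26 (22S)-22,23-epoxide of 25
Conditions: ent-Shi ketone (from L-fructose, 30 mol%), Oxone (2KHSO5·KHSO4·K2SO4), K2CO3, Bu4NHSO4, MeCN/CH2(OMe)2/aq. Na2B4O7 buffer, 0 °C
Reagents that add atoms: potassium peroxymonosulfate, [K+].[O-]S(=O)(=O)OO
Why: Shi epoxidation selects the trisubstituted C22–C23 alkene over the hindered 1,1-disubstituted C10 methylene, and the L-fructose catalyst sets C22 as S, the epimer for which 6-exo attack by O18 would force the C23 unit axial in a chair.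

Step 19
Reactants: 26 (22S)-22,23-epoxide of 25
Product: 27 rings A to D compound with ring D oxepan-22-ol (22S), C14 hydroxyl and C3 silyl ether
Conditions: (±)-camphorsulfonic acid (10 mol%), CH2Cl2, −20 → 0 °C
Reagents that add atoms: none
Why: acid-catalysed intramolecular epoxide opening in which the equatorial C18 hydroxyl attacks the tertiary, cation-stabilising C23 (7-endo, C22 retained) to close ring D, under catalytic acid at low temperature that activates the epoxide but not the C10 methylene towards the C14 hydroxyl.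

Step 20
Reactants: 27 rings A to D compound with ring D oxepan-22-ol
Product: 28 ring D C22 ketone with C3 triethylsilyl ether
Conditions: Dess–Martin periodinane, NaHCO3, CH2Cl2, rt
Reagents that add atoms: none
Why: Dess–Martin oxidation of the only secondary alcohol (C22) to the ring D ketone; the tertiary C14 alcohol cannot be oxidised and the C22 stereocentre disappears.

Step 21
Reactants: 28 ring D C22 ketone with C3 triethylsilyl ether
Product: 29 free C3 alcohol
Conditions: Bu4NF, THF, 0 °C → rt
Reagents that add atoms: none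
Why: fluoride cleavage of the triethylsilyl ether, mild enough for the α-alkoxy ketone and for the tertiary alcohol that sits near the exocyclic alkene.

Step 22
Reactants: 29 free C3 alcohol
Product: 30 target
Conditions: Ac2O, pyridine, DMAP (cat.), CH2Cl2, rt
Reagents that add atoms: acetic anhydride, CC(=O)OC(C)=O
Why: acylation of the secondary C3 alcohol with retention of configuration; the hindered tertiary C14 alcohol does not react under these conditions.

Compound list
1 | geraniol | CC(C)=CCC/C(C)=C/CO | starting material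
2 | (2S,3S)-2,3-epoxygeraniol | OC[C@@H]1O[C@@]1(C)CCC=C(C)C | intermediate
3 | (2S,3S)-2,3-epoxygeranyl trifluoromethanesulfonate | O=S(=O)(OC[C@@H]1O[C@@]1(C)CCC=C(C)C)C(F)(F)F | intermediate
4 | dimethyl (2-oxopropyl)phosphonate | COP(=O)(OC)CC(C)=O | starting material
5 | sodium lithium 1,3-dianion of 4 (not isolated) | [Li+].[Na+].[CH2-]C(=O)[CH-]P(=O)(OC)OC | intermediate
6 | dimethyl [(5S,6S)-5,6-epoxy-6,10-dimethyl-2-oxoundec-9-en-1-yl]phosphonate | COP(=O)(OC)CC(=O)CC[C@@H]1O[C@@]1(C)CCC=C(C)C | intermediate
7 | benzyloxyacetaldehyde | O=CCOCc1ccccc1 | starting material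
8 | (2E,7S,8S)-1-benzyloxy-7,8-epoxy-8,12-dimethyltrideca-2,11-dien-4-one | O=C(/C=C/COCc1ccccc1)CC[C@@H]1O[C@@]1(C)CCC=C(C)C | intermediate
9 | (2E,7S,8S,11R)-1-benzyloxy-7,8:11,12-diepoxy-8,12-dimethyltridec-2-en-4-one | O=C(/C=C/COCc1ccccc1)CC[C@@H]1O[C@@]1(C)CC[C@H]2OC2(C)C | intermediate
10 | (Z)-triethylsilyl enol ether of 9 (C10–OSiEt3, C10=C11) | CC[Si](CC)(CC)O/C(CC[C@@H]1O[C@@]1(C)CC[C@H]2OC2(C)C)=C\CCOCc1ccccc1 | intermediate
11 | trans-fused ring A/B ketone: C3 OSiEt3, C10 ketone, C11 CH2CH2OBn (3R,6S,7S,11S) | O=C1CC[C@@H]2OC(C)(C)[C@H](O[Si](CC)(CC)CC)CC[C@@]2(C)[C@@H]1CCOCc1ccccc1 | intermediate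
12 | ring A/B C10 methylene compound, C13 benzyl ether (3R,6S,7S,11R) | C=C1CC[C@@H]2OC(C)(C)[C@H](O[Si](CC)(CC)CC)CC[C@@]2(C)[C@@H]1CCOCc1ccccc1 | intermediate
13 | ring A/B C13 alcohol | C=C1CC[C@@H]2OC(C)(C)[C@H](O[Si](CC)(CC)CC)CC[C@@]2(C)[C@@H]1CCO | intermediate
14 | ring A/B C13 iodide | C=C1CC[C@@H]2OC(C)(C)[C@H](O[Si](CC)(CC)CC)CC[C@@]2(C)[C@@H]1CCI | intermediate
15 | (R)-3-bromo-2-methylpropan-1-ol | OC[C@@H](C)CBr | starting material
16 | (R)-(3-bromo-2-methylpropoxy)(tert-butyl)dimethylsilane | CC(C)(C)[Si](C)(C)OC[C@@H](C)CBr | intermediate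
17 | Grignard reagent from 16 (not isolated) | CC(C)(C)[Si](C)(C)OC[C@@H](C)C[Mg]Br | intermediate
18 | tert-butyldimethylsilyl ether of (2S,5S,6S)-5,6-epoxy-2,6,10-trimethylundec-9-en-1-ol | CC(C)(C)[Si](C)(C)OC[C@@H](C)CC[C@@H]1O[C@@]1(C)CCC=C(C)C | intermediate
19 | (2S,5S,6S)-5,6-epoxy-2,6,10-trimethylundec-9-en-1-ol | OC[C@@H](C)CC[C@@H]1O[C@@]1(C)CCC=C(C)C | intermediate
20 | (2S,5S,6S)-5,6-epoxy-2,6,10-trimethylundec-9-enal | O=C[C@@H](C)CC[C@@H]1O[C@@]1(C)CCC=C(C)C | intermediate
21 | C13 alkyllithium from 14 (not isolated) | C=C1CC[C@@H]2OC(C)(C)[C@H](O[Si](CC)(CC)CC)CC[C@@]2(C)[C@@H]1CC[Li] | intermediate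
22 | C14 secondary alcohol (both C14 epimers) with C18–C19 epoxide and C22–C23 alkene | C=C1CC[C@@H]2OC(C)(C)[C@H](O[Si](CC)(CC)CC)CC[C@@]2(C)[C@@H]1CCC(O)[C@@H](C)CC[C@@H]3O[C@@]3(C)CCC=C(C)C | intermediate
23 | ring A/B C14 ketone with C18–C19 epoxide and C22–C23 alkene (3R,6S,7S,11R,15S,18S,19S) | C=C1CC[C@@H]2OC(C)(C)[C@H](O[Si](CC)(CC)CC)CC[C@@]2(C)[C@@H]1CCC(=O)[C@@H](C)CC[C@@H]3O[C@@]3(C)CCC=C(C)C | intermediate
24 | C14,C18 bis(chlorotitanocene) dialkoxide of 25 (not isolated) | C=C1CC[C@@H]2OC(C)(C)[C@H](O[Si](CC)(CC)CC)CC[C@@]2(C)[C@@H]1CC[C@]1(O[Ti](Cl)(C3C=CC=C3)C3C=CC=C3)[C@@H](C)CC[C@H](O[Ti](Cl)(C3C=CC=C3)C3C=CC=C3)[C@@]1(C)CCC=C(C)C | intermediate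
25 | rings A, B and C diol with C14 and C18 hydroxyls and homoprenyl chain (3R,6S,7S,11R,14S,15S,18S,19R) | C=C1CC[C@@H]2OC(C)(C)[C@H](O[Si](CC)(CC)CC)CC[C@@]2(C)[C@@H]1CC[C@]1(O)[C@@H](C)CC[C@H](O)[C@@]1(C)CCC=C(C)C | intermediate
26 | (22S)-22,23-epoxide of 25 | C=C1CC[C@@H]2OC(C)(C)[C@H](O[Si](CC)(CC)CC)CC[C@@]2(C)[C@@H]1CC[C@]1(O)[C@@H](C)CC[C@H](O)[C@@]1(C)CC[C@@H]3OC3(C)C | intermediate
27 | rings A to D compound with ring D (22S)-oxepan-22-ol, C14 hydroxyl, C3 OSiEt3 | C=C1CC[C@@H]2OC(C)(C)[C@H](O[Si](CC)(CC)CC)CC[C@@]2(C)[C@@H]1CC[C@]1(O)[C@@H](C)CC[C@@H]3OC(C)(C)[C@@H](O)CC[C@]31C | intermediate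
28 | ring D C22 ketone with C3 OSiEt3 | C=C1CC[C@@H]2OC(C)(C)[C@H](O[Si](CC)(CC)CC)CC[C@@]2(C)[C@@H]1CC[C@]1(O)[C@@H](C)CC[C@@H]3OC(C)(C)C(=O)CC[C@]31C | intermediate
29 | free C3 alcohol | C=C1CC[C@@H]2OC(C)(C)[C@H](O)CC[C@@]2(C)[C@@H]1CC[C@]1(O)[C@@H](C)CC[C@@H]3OC(C)(C)C(=O)CC[C@]31C | intermediate
30 | target | C=C1CC[C@@H]2OC(C)(C)[C@H](OC(C)=O)CC[C@@]2(C)[C@@H]1CC[C@]1(O)[C@@H](C)CC[C@@H]2OC(C)(C)C(=O)CC[C@]21C | target

Total step count: 22 steps.
Longest linear sequence: 18 steps (steps 1–10 and 15–22, from geraniol).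

Steps most likely to fail

Step 17. Two processes threaten it. The C19 radical may be reduced by a second Cp2TiCl and eliminate to an allylic alcohol before it reaches the hindered carbonyl. Facial discrimination at the planar C19 radical (methyl against the C20 chain) and at C14 may also be weak, giving epimers at the two new centres. The fallback closes the same bond by an ionic, chelation-controlled route, setting out from 23 and returning at 25.
- MgBr2·OEt2 in Et2O at −20 °C should open the epoxide at its tertiary carbon to the C19 bromide with C18 alcohol F1.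
- Buffered Dess–Martin oxidation should give the C19-bromo C14,C18-diketone F2.
- SmI2 (divalent samarium) in THF at −78 °C should reduce the tertiary α-bromo ketone to the C18 samarium enolate, regiospecific at C19, which adds to the C14 ketone in an intramolecular Reformatsky-type aldol through a chelated chair to give the ring C β-hydroxy ketone F3.
- Me4NBH(OAc)3 in MeCN/AcOH should deliver hydride from the C14 hydroxyl to give the 1,3-anti diol, which is 25.

Step 7. The silyl-activated C2–C3 epoxide may undergo hydride shift or elimination, or the enol silane may attack the C6–C7 epoxide directly, before the oxepane oxygen has bridged; the C6–C11 bond also joins a quaternary to a tertiary carbon. The fallback cyclises with the unsubstituted terminal enol silane and attaches the side chain afterwards, setting out from 3 and returning at 11.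
- The lithium enolate of acetone (from isopropenyl acetate and MeLi) should be alkylated by 3 to (5S,6S)-5,6-epoxy-6,10-dimethylundec-9-en-2-one F4.
- Shi epoxidation as in step 5 should give the (9R)-diepoxy ketone F5.
- LiN(iPr)2 and Et3SiCl at −78 °C should give the terminal enol silane F6.
- Et3SiOTf as in step 7 should give the C11-unsubstituted ring A/B ketone F7.
- 2-Iodoxybenzoic acid in DMSO should give the only possible enone, the C8–C9 enone F8.
- Kinetic deprotonation at C11 with LiN(iPr)2 and alkylation with 2-(benzyloxy)ethyl triflate should give the C11-alkylated enone F9.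
- Conjugate reduction with [(Ph3P)CuH]6 and equilibration with DBU should give 11.

Step 19. 6-exo attack of O18 at C22, or attack by the C14 hydroxyl, may compete with 7-endo attack at C23. The fallback uses Markovnikov alkoxymercuration of the alkene itself, with the C14 hydroxyl masked so that the C10 methylene finds no partner, setting out from 25 and returning at 29.
- Me3SiOTf and 2,6-lutidine should give the C14,C18 bis(trimethylsilyl) ether F10.
- K2CO3 in MeOH at 0 °C should remove the less hindered C18 silyl group to give the C14 trimethylsilyl ether F11.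
- Hg(OCOCF3)2 (divalent mercury) in MeNO2 at −20 °C should add O18 to tertiary C23 and close ring D as the C22 organomercurial F12.
- NaBH4 under O2 in DMF should give the C22 alcohol F13.
- Dess–Martin oxidation should give the C22 ketone F14.
- Bu4NF should remove both silyl groups to give 29.

Further compounds
F1 | step 17 | C19 bromide with C18 alcohol from opening of the epoxide of 23 (C14 ketone kept) | C=C1CC[C@@H]2OC(C)(C)[C@H](O[Si](CC)(CC)CC)CC[C@@]2(C)[C@@H]1CCC(=O)[C@@H](C)CC[C@H](O)[C@](C)(Br)CCC=C(C)C
F2 | step 17 | C19-bromo C14,C18-diketone | C=C1CC[C@@H]2OC(C)(C)[C@H](O[Si](CC)(CC)CC)CC[C@@]2(C)[C@@H]1CCC(=O)[C@@H](C)CCC(=O)[C@](C)(Br)CCC=C(C)C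
F3 | step 17 | ring C β-hydroxy ketone (C14 hydroxyl, C18 ketone) | C=C1CC[C@@H]2OC(C)(C)[C@H](O[Si](CC)(CC)CC)CC[C@@]2(C)[C@@H]1CC[C@]1(O)[C@@H](C)CCC(=O)[C@@]1(C)CCC=C(C)C
F4 | step 7 | (5S,6S)-5,6-epoxy-6,10-dimethylundec-9-en-2-one | CC(=O)CC[C@@H]1O[C@@]1(C)CCC=C(C)C
F5 | step 7 | (5S,6S,9R)-5,6:9,10-diepoxy-6,10-dimethylundecan-2-one | CC(=O)CC[C@@H]1O[C@@]1(C)CC[C@H]2OC2(C)C
F6 | step 7 | terminal triethylsilyl enol ether of F5 | C=C(O[Si](CC)(CC)CC)CC[C@@H]1O[C@@]1(C)CC[C@H]2OC2(C)C
F7 | step 7 | C11-unsubstituted ring A/B ketone with C3 OSiEt3 | O=C1CC[C@@H]2OC(C)(C)[C@H](O[Si](CC)(CC)CC)CC[C@@]2(C)C1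
F8 | step 7 | ring A/B C8–C9 enone | O=C1C=C[C@@H]2OC(C)(C)[C@H](O[Si](CC)(CC)CC)CC[C@@]2(C)C1
F9 | step 7 | C11-(2-benzyloxyethyl) ring A/B enone (C11 epimers converge on equilibration) | O=C1C=C[C@@H]2OC(C)(C)[C@H](O[Si](CC)(CC)CC)CC[C@@]2(C)[C@@H]1CCOCc1ccccc1
F10 | step 19 | C14,C18 bis(trimethylsilyl) ether of 25 | C=C1CC[C@@H]2OC(C)(C)[C@H](O[Si](CC)(CC)CC)CC[C@@]2(C)[C@@H]1CC[C@]1(O[Si](C)(C)C)[C@@H](C)CC[C@H](O[Si](C)(C)C)[C@@]1(C)CCC=C(C)C
F11 | step 19 | C14 trimethylsilyl ether of 25 (C18 hydroxyl free) | C=C1CC[C@@H]2OC(C)(C)[C@H](O[Si](CC)(CC)CC)CC[C@@]2(C)[C@@H]1CC[C@]1(O[Si](C)(C)C)[C@@H](C)CC[C@H](O)[C@@]1(C)CCC=C(C)C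
F12 | step 19 | ring D oxepane C22 organomercurial trifluoroacetate (C22 epimers) | C=C1CC[C@@H]2OC(C)(C)[C@H](O[Si](CC)(CC)CC)CC[C@@]2(C)[C@@H]1CC[C@]1(O[Si](C)(C)C)[C@@H](C)CC[C@@H]3OC(C)(C)C([Hg]OC(=O)C(F)(F)F)CC[C@]31C
F13 | step 19 | ring D oxepan-22-ol with C14 trimethylsilyl ether (C22 epimers) | C=C1CC[C@@H]2OC(C)(C)[C@H](O[Si](CC)(CC)CC)CC[C@@]2(C)[C@@H]1CC[C@]1(O[Si](C)(C)C)[C@@H](C)CC[C@@H]3OC(C)(C)C(O)CC[C@]31C
F14 | step 19 | ring D C22 ketone with C14 trimethylsilyl and C3 triethylsilyl ethers | C=C1CC[C@@H]2OC(C)(C)[C@H](O[Si](CC)(CC)CC)CC[C@@]2(C)[C@@H]1CC[C@]1(O[Si](C)(C)C)[C@@H](C)CC[C@@H]3OC(C)(C)C(=O)CC[C@]31C
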